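**Plan**

1. Numbering (labdane): ring A = C1–C5 and C10, ring B = C5–C10; C17 = CH2 on C8, C18 = CH3 and C19 = CH2O on C4, C20 = CH3 on C10, side chain C11–C16 on C9.
2. Retrosynthesis: cut the C19–O acyl bond and the cinnamate C=C, then the diene (back to a C13≡C16 alkyne), C8=C17 (back to a C8 ketone) and C9–C11; ring B is then opened at C6–C7 and C9–C10 at once.
3. Enabling feature: C8, the carbon under the exocyclic methylene, is a latent ketone, so C7–C8–C9 is an acetone unit (a 1,3-dinucleophile as its enamine) and C6–C5–C10 is the acyl, α and β carbon of a ring A cyclohexenecarbonyl chloride (a 1,3-dielectrophile). A temporary N–C6 bond carries C9 onto the hindered C10 by a [3,3] shift and is cleaved in the same event; the ketene set free closes C6–C7.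
4. Forward: ring A acid chloride (six steps from 2,6-dimethylcyclohexanone) → ring B by the [3+3] event → reductive carbonyl transposition (C6 oxygen out, C8 ketone in) → C9 side chain → C8 methylene → diene → Z-coumarate on C19.
5. Stereochemistry: C4 by catalysis (asymmetric hydroxymethylation); C10 relayed from C4 in the sigmatropic shift; C5 and C9 by thermodynamic control (trans fusion, equatorial side chain); Z alkene by a diaryl phosphonate olefination.

Key step: step 8

Remark: commercial 1 is used as its cis/trans mixture because the CH stereocentre next to the carbonyl is destroyed in step 4; in the descriptions "syn/anti to CH3-20" gives the relative configuration and the SMILES give the absolute one.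

**Route**

Step 1
Reactants: 1 2,6-dimethylcyclohexan-1-one
Product: 2 2,6-dimethyl-1-(trimethylsilyloxy)cyclohex-1-ene
Conditions: Me3SiOTf, Et3N, CH2Cl2, 0 °C to rt
Reagents that add atoms: trimethylsilyl trifluoromethanesulfonate, C[Si](C)(C)OS(=O)(=O)C(F)(F)F
Why: Soft enolisation and O-silylation (silyl enol ether formation); both α-carbons are equivalent, so a single tetrasubstituted enol ether should form.

Step 2
Reactants: 2 silyl enol ether
Product: 3 (2S)-2-(hydroxymethyl)-2,6-dimethylcyclohexan-1-one
Conditions: aq. HCHO, Sc(OTf)3 (10 mol%), 6,6'-bis(1-hydroxy-2,2-dimethylpropyl)-2,2'-bipyridine (12 mol%, the enantiomer that leads to (S)-3), DME/H2O 9:1, −20 °C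
Reagents that add atoms: formaldehyde, C=O
Why: Catalytic asymmetric Mukaiyama aldol (hydroxymethylation) with aqueous formaldehyde; the chiral scandium–bipyridine complex selects one face of the enol ether and so sets the quaternary C4 stereocentre.

Step 3
Reactants: 3 hydroxy ketone
Product: 4 (2S)-2-{[tert-butyl(diphenyl)silyl]oxymethyl}-2,6-dimethylcyclohexan-1-one
Conditions: t-BuPh2SiCl, imidazole, CH2Cl2, 0 °C to rt
Reagents that add atoms: tert-butyl(chloro)diphenylsilane, CC(C)(C)[Si](Cl)(c1ccccc1)c1ccccc1
Why: Silylation of the primary alcohol blocks retro-aldol loss of formaldehyde and installs the bulky group that later biases the faces of ring A.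

Step 4
Reactants: 4 silyl ether ketone
Product: 5 (6S)-6-{[tert-butyl(diphenyl)silyl]oxymethyl}-2,6-dimethylcyclohex-1-en-1-yl trifluoromethanesulfonate
Conditions: KN(SiMe3)2, THF, −78 °C; PhNTf2, −78 to 0 °C
Reagents that add atoms: N-phenylbis(trifluoromethanesulfonimide), O=S(=O)(N(c1ccccc1)S(=O)(=O)C(F)(F)F)C(F)(F)F
Why: Only the CH(CH3) α-carbon (future C10) can be deprotonated, so the potassium enolate should be trapped regiospecifically as the tetrasubstituted enol triflate.

Step 5
Reactants: 5 enol triflate
Product: 6 (6R)-6-{[tert-butyl(diphenyl)silyl]oxymethyl}-2,6-dimethylcyclohex-1-ene-1-carboxylic acid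
Conditions: Pd(OAc)2 (5 mol%), 1,1'-bis(diphenylphosphino)ferrocene, CO (1 atm), Et3N, DMF/H2O, 70 °C; then 1 M HCl
Reagents that add atoms: carbon monoxide, [C-]#[O+]; water, O
Why: Palladium-catalysed hydroxycarbonylation of a vinyl triflate (oxidative addition, CO insertion, hydrolysis of the acylpalladium) brings in C6 at the acid oxidation level.

Step 6
Reactants: 6 acid
Product: 7 (6R)-6-{[tert-butyl(diphenyl)silyl]oxymethyl}-2,6-dimethylcyclohex-1-ene-1-carbonyl chloride
Conditions: (COCl)2, DMF (cat.), CH2Cl2, 0 °C to rt; evaporate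
Reagents that add atoms: oxalyl chloride, O=C(Cl)C(Cl)=O
Why: Vilsmeier-type activation should convert the hindered acid into its chloride without affecting the silyl ether (acyl chloride formation).

Step 7
Reactants: 8 2,2-dimethoxypropane; 9 morpholine
Product: 10 4-(prop-1-en-2-yl)morpholine
Conditions: p-TsOH (1 mol%), neat, 90 °C, MeOH distilled off; then distillation
Reagents that add atoms: none
Why: Acid-catalysed exchange of the ketal with the amine and loss of methanol (enamine formation) gives the symmetrical acetone enamine.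

Step 8
Reactants: 7 acid chloride; 10 acetone enamine
Product: 13 bicyclic vinylogous amide (trans-fused 8-morpholino-7-en-6-one), via N-acylenammonium chloride 11 (not isolated), via ketene iminium chloride 12 (not isolated)
Conditions: 10 (2.2 equiv), toluene, 0 °C then 110 °C, no tertiary amine; aq. NaHCO3 work-up
Reagents that add atoms: none
Why: Proposed new method: N-acylation of 10 by 7 gives enammonium salt 11, whose charge-accelerated 3-aza-Cope ([3,3]) shift through a chair transition state joins the enamine carbon (C9) to the fully substituted ring carbon C10 and releases ketene iminium 12; the second equivalent of 10 deprotonates the iminium methyl group, the new enamine carbon (C7) acylates the ketene carbon C6, and proton transfer leaves 13. The closest known reaction type is the [3+3] annulation of ketone enamines with acryloyl, crotonoyl and methacryloyl chlorides to cyclohexane-1,3-dione derivatives; a fully substituted β-carbon that becomes a ring-fusion quaternary centre has not been shown, hence the label. Ring B closes by C-acylation of the ketene (6-exo-dig with respect to the ketene C=O), after the C9–C10 bond has been made inside the six-membered sigmatropic array. C10 is controlled by C4: the shift should occur on the face of the ring A alkene anti to the pseudoaxial CH2OSi group, the larger C4 substituent avoiding allylic strain with the acyl group. C5 is set by protonation of the C5=C6 enolate and equilibration next to the vinylogous amide carbonyl, which should favour the trans fusion. The step needs the sigmatropic path to outrun γ-deprotonation of 11 to a vinylketene and needs the facial bias: no tertiary amine is present, the symmetrical enamine gives the same product whether N- or C-acylation comes first, and the bulky silyl ether supplies the bias.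

Step 9
Reactants: 13 vinylogous amide
Product: 15 bicyclic enone (trans-fused 6-en-8-one), via amino allylic alcohol 14 (not isolated)
Conditions: LiAlH4, THF, 0 °C to rt; then 2 M HCl, THF, rt
Reagents that add atoms: water, O
Why: 1,2-Reduction of the vinylogous amide carbonyl, then hydrolysis of the enamine and β-elimination of water (reductive 1,3-carbonyl transposition) should remove the C6 oxygen and unveil the C8 ketone without touching a stereocentre.

Step 10
Reactants: 15 enone; 16 (4-iodobut-1-yn-1-yl)trimethylsilane
Product: 17 C9-alkylated enone (C9 epimers)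
Conditions: LiN(i-Pr)2, THF, −78 °C; 16, DMPU, −78 to −20 °C
Reagents that add atoms: none
Why: Kinetic deprotonation of the enone occurs at the α' carbon (C9) and the cross-conjugated lithium enolate is alkylated by the primary iodide (enolate alkylation); the C9 configuration is corrected in step 11.

Step 11
Reactants: 17 alkylated enone
Product: 19 alkynyl ketone (C9 side chain syn to CH3-20), via saturated silylalkyne ketone 18 (not isolated)
Conditions: LiBH(s-Bu)3, THF, −78 °C; then MeOH, K2CO3, rt to 40 °C
Reagents that add atoms: none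
Why: Conjugate hydride reduction of the enone, then base-mediated methanolysis of the alkynyl C–Si bond and equilibration of the enolisable C9 centre to the more stable equatorial side chain (H-9 syn to H-5).

Step 12
Reactants: 19 alkynyl ketone
Product: 20 exocyclic alkene (C8=C17) with but-3-ynyl side chain
Conditions: Ph3PCH3Br, KOt-Bu (excess), toluene, rt to 90 °C
Reagents that add atoms: methyltriphenylphosphonium bromide, C[P+](c1ccccc1)(c1ccccc1)c1ccccc1.[Br-]
Why: Wittig methylenation of the hindered C8 ketone with excess ylide (the acetylide formed alongside is inert); once C8 is an alkene carbon, C9 can no longer epimerise.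

Step 13
Reactants: 20 silyl ether
Product: 21 enyne alcohol (free C19 hydroxyl)
Conditions: Bu4NF, THF, 50 °C
Reagents that add atoms: none
Why: Fluoride-induced cleavage of the neopentyl silyl ether (desilylation); alkyne and alkene are inert.

Step 14
Reactants: 21 enyne alcohol
Product: 22 (4R,5S,9R,10S)-labda-8(17),13(16),14-trien-19-ol
Conditions: ethylene (1 atm), second-generation Grubbs catalyst (5 mol%), CH2Cl2, rt to 40 °C
Reagents that add atoms: ethylene, C=C
Why: Ene–yne cross-metathesis of the terminal alkyne with ethylene should give the 2-substituted buta-1,3-diene; the hindered 1,1-disubstituted C8=C17 alkene is a poor metathesis partner.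

Step 15
Reactants: 22 trienol
Product: 23 C19 bromoacetate
Conditions: BrCH2COBr, pyridine, CH2Cl2, 0 °C
Reagents that add atoms: bromoacetyl bromide, O=C(Br)CBr
Why: Acylation of the hindered primary alcohol with a reactive acyl bromide (esterification).

Step 16
Reactants: 23 bromoacetate
Product: 24 C19 (diphenoxyphosphoryl)acetate
Conditions: (PhO)2P(O)H, Et3N, CH2Cl2, 0 °C to rt
Reagents that add atoms: diphenyl phosphite, O=[PH](Oc1ccccc1)Oc1ccccc1
Why: Michaelis–Becker alkylation of the phosphite anion by the α-bromo ester gives the diaryl phosphonoacetate.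

Step 17
Reactants: 24 phosphonoacetate; 25 4-[(tert-butyldimethylsilyl)oxy]benzaldehyde
Product: 26 Z-coumarate with silyl-protected phenol
Conditions: NaH, THF, 0 °C; 25, −78 to −20 °C, dark
Reagents that add atoms: none
Why: Z-selective Horner–Wadsworth–Emmons olefination; with a diaryl phosphonate the adduct collapses faster than it equilibrates, so the Z enoate should form under kinetic control.

Step 18
Reactants: 26 silyl-protected ester
Product: 27 target (4R,5S,9R,10S)-labda-8(17),13(16),14-trien-19-yl (2Z)-3-(4-hydroxyphenyl)prop-2-enoate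
Conditions: Bu4NF, AcOH, THF, 0 °C, dark
Reagents that add atoms: none
Why: Buffered fluoride cleavage of the aryl silyl ether at low temperature in the dark should avoid phenoxide-mediated Z to E isomerisation.

**Compound list**

1 | 2,6-dimethylcyclohexan-1-one (cis/trans mixture) | CC1CCCC(C)C1=O | starting material
2 | 2,6-dimethyl-1-(trimethylsilyloxy)cyclohex-1-ene (racemic) | CC1CCCC(C)=C1O[Si](C)(C)C | intermediate
3 | (2S)-2-(hydroxymethyl)-2,6-dimethylcyclohexan-1-one (both C6 epimers) | CC1CCC[C@@](C)(CO)C1=O | intermediate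
4 | (2S)-2-{[tert-butyl(diphenyl)silyl]oxymethyl}-2,6-dimethylcyclohexan-1-one | CC1CCC[C@@](C)(CO[Si](c2ccccc2)(c2ccccc2)C(C)(C)C)C1=O | intermediate
5 | (6S)-6-{[tert-butyl(diphenyl)silyl]oxymethyl}-2,6-dimethylcyclohex-1-en-1-yl trifluoromethanesulfonate | CC1=C(OS(=O)(=O)C(F)(F)F)[C@](C)(CO[Si](c2ccccc2)(c2ccccc2)C(C)(C)C)CCC1 | intermediate
6 | (6R)-6-{[tert-butyl(diphenyl)silyl]oxymethyl}-2,6-dimethylcyclohex-1-ene-1-carboxylic acid | CC1=C(C(O)=O)[C@](C)(CO[Si](c2ccccc2)(c2ccccc2)C(C)(C)C)CCC1 | intermediate
7 | (6R)-6-{[tert-butyl(diphenyl)silyl]oxymethyl}-2,6-dimethylcyclohex-1-ene-1-carbonyl chloride | CC1=C(C(Cl)=O)[C@](C)(CO[Si](c2ccccc2)(c2ccccc2)C(C)(C)C)CCC1 | intermediate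
8 | 2,2-dimethoxypropane | COC(C)(C)OC | starting material
9 | morpholine | C1COCCN1 | starting material
10 | 4-(prop-1-en-2-yl)morpholine | C=C(C)N1CCOCC1 | intermediate
11 | 4-{[(6R)-6-{[tert-butyl(diphenyl)silyl]oxymethyl}-2,6-dimethylcyclohex-1-en-1-yl]carbonyl}-4-(prop-1-en-2-yl)morpholin-4-ium chloride | CC1=C(C(=O)[N+]2(CCOCC2)C(C)=C)[C@](C)(CO[Si](c2ccccc2)(c2ccccc2)C(C)(C)C)CCC1.[Cl-] | intermediate (not isolated)
12 | ketene iminium chloride: ring A ketene (C5=C6=O) whose C10 carries CH3-20 and the CH2–C(CH3)=N+(morpholinium) arm, this arm anti to CH2OSi on C4 | CC(C[C@]1(C)CCC[C@@](C)(CO[Si](c2ccccc2)(c2ccccc2)C(C)(C)C)C1=C=O)=[N+]1CCOCC1.[Cl-] | intermediate (not isolated)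
13 | bicyclic vinylogous amide: trans-decalin core with C6 ketone, C7=C8 alkene, morpholin-4-yl on C8, C9 as CH2; H-5 anti and CH2OSi-19 syn to CH3-20 | C1C(N3CCOCC3)=CC(=O)[C@@H]2[C@](C)(CO[Si](c3ccccc3)(c3ccccc3)C(C)(C)C)CCC[C@@]12C | intermediate
14 | amino allylic alcohol: as 13 with C6 carbinol in place of the ketone (both C6 epimers) | C1C(N3CCOCC3)=CC(O)[C@@H]2[C@](C)(CO[Si](c3ccccc3)(c3ccccc3)C(C)(C)C)CCC[C@@]12C | intermediate (not isolated)
15 | bicyclic enone: C8 ketone, C6=C7 alkene, C9 as CH2; H-5 anti and CH2OSi-19 syn to CH3-20 | C1C(=O)C=C[C@@H]2[C@](C)(CO[Si](c3ccccc3)(c3ccccc3)C(C)(C)C)CCC[C@@]12C | intermediate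
16 | (4-iodobut-1-yn-1-yl)trimethylsilane | C[Si](C)(C)C#CCCI | starting material
17 | enone 15 carrying a 4-(trimethylsilyl)but-3-ynyl group on C9 (C9 epimers) | C[Si](C)(C)C#CCCC1C(=O)C=C[C@@H]2[C@](C)(CO[Si](c3ccccc3)(c3ccccc3)C(C)(C)C)CCC[C@@]12C | intermediate
18 | saturated C8 ketone with 4-(trimethylsilyl)but-3-ynyl on C9 (C9 epimers) | C[Si](C)(C)C#CCCC1C(=O)CC[C@@H]2[C@](C)(CO[Si](c3ccccc3)(c3ccccc3)C(C)(C)C)CCC[C@@]12C | intermediate (not isolated)
19 | saturated C8 ketone with but-3-ynyl on C9, side chain syn to CH3-20 (equatorial), trans ring fusion | C#CCC[C@@H]1C(=O)CC[C@@H]2[C@](C)(CO[Si](c3ccccc3)(c3ccccc3)C(C)(C)C)CCC[C@@]12C | intermediate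
20 | as 19 with C8=CH2 (C17) in place of the ketone | C#CCC[C@@H]1C(=C)CC[C@@H]2[C@](C)(CO[Si](c3ccccc3)(c3ccccc3)C(C)(C)C)CCC[C@@]12C | intermediate
21 | as 20 with free C19 hydroxyl | C#CCC[C@@H]1C(=C)CC[C@@H]2[C@](C)(CO)CCC[C@@]12C | intermediate
22 | (4R,5S,9R,10S)-labda-8(17),13(16),14-trien-19-ol | C=CC(=C)CC[C@@H]1C(=C)CC[C@@H]2[C@](C)(CO)CCC[C@@]12C | intermediate
23 | (4R,5S,9R,10S)-labda-8(17),13(16),14-trien-19-yl bromoacetate | C=CC(=C)CC[C@@H]1C(=C)CC[C@@H]2[C@](C)(COC(=O)CBr)CCC[C@@]12C | intermediate
24 | (4R,5S,9R,10S)-labda-8(17),13(16),14-trien-19-yl (diphenoxyphosphoryl)acetate | C=CC(=C)CC[C@@H]1C(=C)CC[C@@H]2[C@](C)(COC(=O)CP(=O)(Oc3ccccc3)Oc3ccccc3)CCC[C@@]12C | intermediate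
25 | 4-[(tert-butyldimethylsilyl)oxy]benzaldehyde | CC(C)(C)[Si](C)(C)Oc1ccc(C=O)cc1 | starting material
26 | (4R,5S,9R,10S)-labda-8(17),13(16),14-trien-19-yl (2Z)-3-{4-[(tert-butyldimethylsilyl)oxy]phenyl}prop-2-enoate | C=CC(=C)CC[C@@H]1C(=C)CC[C@@H]2[C@](C)(COC(=O)/C=C\c3ccc(O[Si](C)(C)C(C)(C)C)cc3)CCC[C@@]12C | intermediate
27 | (4R,5S,9R,10S)-labda-8(17),13(16),14-trien-19-yl (2Z)-3-(4-hydroxyphenyl)prop-2-enoate (CNP0131099.2) | C=CC(=C)CC[C@@H]1C(=C)CC[C@@H]2[C@](C)(COC(=O)/C=C\c3ccc(O)cc3)CCC[C@@]12C | target

**Count and risks**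

Total step count: 18. Longest linear sequence: 17 steps (steps 1–6 and 8–18; step 7 is a one-step side branch).

Steps most likely to fail:

Step 8 (Proposed new method). The N-acylation/[3,3] sequence may lose to γ-deprotonation of the acylammonium ion (vinylketene formation), the cascade may stop after acylation without the second ring closure, or the facial selectivity at C10 may be low. The fallback uses known chemistry, sets out from acid 6 and comes back at enone 15. Acid 6 is reduced with LiAlH4 to allylic alcohol F1, which is acetoacetylated with 2,2,6-trimethyl-4H-1,3-dioxin-4-one in xylene at 140 °C to acetoacetate F2. Carroll rearrangement of F2 at about 190 °C, with loss of CO2, forms C9–C10 through a six-membered chair under the same facial bias and gives methyl ketone F3. Hydroboration–oxidation (BH3·THF; H2O2, NaOH) gives diol F4, Dess–Martin oxidation gives keto aldehyde F5, and KOH in MeOH closes C6–C7 by aldol condensation with equilibration at C5 to give 15.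

Step 10. C-alkylation of the hindered enolate next to the quaternary C10 may be slow, with dehydrohalogenation of the homopropargylic iodide and proton transfer taking over. The fallback sets out from enone 15 and comes back at 17. Enone 15 is condensed with 1,1-dimethylhydrazine (AcOH cat., EtOH) to N,N-dimethylhydrazone F6. Its more nucleophilic aza-enolate (LiN(i-Pr)2, THF, −78 °C) is alkylated with 16 to alkylated hydrazone F7, and hydrolysis with aqueous CuCl2 at pH 7 returns ketone 17.

Step 2. Enantioselection may be insufficient on a fully aliphatic tetrasubstituted silyl enol ether, and hydrolysis of the enol ether or retro-aldol loss of formaldehyde may compete. The fallback sets out from 2 and comes back at 3. Racemic hydroxymethylation (aq. HCHO, Yb(OTf)3, THF/H2O) gives racemic hydroxy ketone F8. Lipase-catalysed acylation with vinyl acetate then converts the unwanted enantiomer into (R)-acetate F9 and leaves (S)-alcohol 3, which is separated by chromatography; should the enzyme prefer the (S)-alcohol, its acetate would be isolated and cleaved enzymatically instead.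

**Further compounds**

F1 | step 8 | [(6R)-6-{[tert-butyl(diphenyl)silyl]oxymethyl}-2,6-dimethylcyclohex-1-en-1-yl]methanol | CC1=C(CO)[C@](C)(CO[Si](c2ccccc2)(c2ccccc2)C(C)(C)C)CCC1
F2 | step 8 | [(6R)-6-{[tert-butyl(diphenyl)silyl]oxymethyl}-2,6-dimethylcyclohex-1-en-1-yl]methyl 3-oxobutanoate | CC1=C(COC(=O)CC(C)=O)[C@](C)(CO[Si](c2ccccc2)(c2ccccc2)C(C)(C)C)CCC1
F3 | step 8 | 1-[3-{[tert-butyl(diphenyl)silyl]oxymethyl}-1,3-dimethyl-2-methylidenecyclohexyl]propan-2-one (acetonyl group anti to CH2OSi) | CC(=O)C[C@]1(C)CCC[C@@](C)(CO[Si](c2ccccc2)(c2ccccc2)C(C)(C)C)C1=C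
F4 | step 8 | diol from F3: 2-(hydroxymethyl) ring carbon and propan-2-ol side chain (stereoisomers at the two new centres) | CC(O)C[C@]1(C)CCC[C@@](C)(CO[Si](c2ccccc2)(c2ccccc2)C(C)(C)C)C1CO
F5 | step 8 | keto aldehyde: 2-{[tert-butyl(diphenyl)silyl]oxymethyl}-2,6-dimethyl-6-(2-oxopropyl)cyclohexane-1-carbaldehyde (C1 epimers) | CC(=O)C[C@]1(C)CCC[C@@](C)(CO[Si](c2ccccc2)(c2ccccc2)C(C)(C)C)C1C=O
F6 | step 10 | N,N-dimethylhydrazone of enone 15 | C1C(=NN(C)C)C=C[C@@H]2[C@](C)(CO[Si](c3ccccc3)(c3ccccc3)C(C)(C)C)CCC[C@@]12C
F7 | step 10 | N,N-dimethylhydrazone of ketone 17 (C9 epimers) | C[Si](C)(C)C#CCCC1C(=NN(C)C)C=C[C@@H]2[C@](C)(CO[Si](c3ccccc3)(c3ccccc3)C(C)(C)C)CCC[C@@]12C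
F8 | step 2 | racemic 2-(hydroxymethyl)-2,6-dimethylcyclohexan-1-one | CC1CCCC(C)(CO)C1=O
F9 | step 2 | [(1R)-1,3-dimethyl-2-oxocyclohexyl]methyl acetate | CC1CCC[C@](C)(COC(C)=O)C1=O
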